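**Strategy.** The tetrahydropyran ring (O1, C2–C6) carries oxygen at C4 between C3 and C5, so it is read as a hetero-Diels–Alder adduct of a C2=C3–C4(OSiEt3)=C5 silyloxydiene and the C6=O1 carbonyl of an aldehyde. The diene already holds the complete C3 side chain with both of its stereocentres and three of the four aryl groups; the dienophile is 3-(4-silyloxyphenyl)propanal. One catalyst-controlled operation forms C5–C6 and O1–C2, sets C6 and C2 (cis) and, on hydrolysis of the enol ether, C3 and the C4 ketone. A rhodium-catalysed three-component coupling builds the diene precursor; axial-selective reduction and desilylation finish the synthesis.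

Key step: step 8

Atom labels: ring O1, C2 (aryl-bearing), C3, C4 (oxygen-bearing), C5, C6 (arylethyl-bearing); side chain on C3: C1′ (styryl-bearing), C2′, C3′ (carbinol).
Abbreviations: TBS = tert-butyldimethylsilyl, TES = triethylsilyl, ArTBS = 4-[(tert-butyldimethylsilyl)oxy]phenyl.
Assumption: the facial sense of the three catalyst-controlled steps (2, 5 and 8) is taken from the usual behaviour of each catalyst class with simple analogues; if one proves opposite, the mirror-image ligand is used and nothing else changes.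

**Step 1**
Reactants: 1 tert-butyl(4-iodophenoxy)dimethylsilane; 2 prop-2-en-1-ol
Product: 3 3-(ArTBS)propanal
Conditions: Pd(OAc)2 (3 mol%), Bu4NCl, NaHCO3, DMF, 45 °C
Reagents that add atoms: none
Why: Heck arylation of allyl alcohol under ligand-free phase-transfer conditions, in which the aryl group adds to the terminal alkene carbon and β-hydride elimination towards the carbinol gives the enol and hence the 3-arylpropanal; no stereocentre is formed.

**Step 2**
Reactants: 3 3-(ArTBS)propanal; 4 allyltributylstannane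
Product: 5 (S)-1-(ArTBS)hex-5-en-3-ol
Conditions: (R)-BINOL (10 mol%), Ti(OiPr)4 (10 mol%), 4 Å MS, CH2Cl2, −20 °C; aq. NaHCO3
Reagents that add atoms: none
Why: Keck asymmetric allylation, in which the BINOL–titanium Lewis acid binds the aldehyde and allyl transfer from tin to its Re face sets C3′ as S.

**Step 3**
Reactants: 5 (S)-1-(ArTBS)hex-5-en-3-ol
Product: 6 (S)-3-(TBSO)-1-(ArTBS)hex-5-ene
Conditions: TBSCl, imidazole, DMF, rt
Reagents that add atoms: tert-butyldimethylsilyl chloride, CC(C)(C)[Si](C)(C)Cl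
Why: Standard silylation of a secondary alcohol, which leaves the stereocentre untouched.

**Step 4**
Reactants: 6 (S)-3-(TBSO)-1-(ArTBS)hex-5-ene; 7 but-3-en-2-one
Product: 8 (3E,6S)-6-(TBSO)-8-(ArTBS)oct-3-en-2-one
Conditions: second-generation Grubbs catalyst (5 mol%), 7 (3 equiv), CH2Cl2, 40 °C
Reagents that add atoms: none
Why: Olefin cross-metathesis of a reactive terminal alkene with an electron-poor enone partner, which favours the cross product and the E alkene.

**Step 5**
Reactants: 8 (3E,6S)-6-(TBSO)-8-(ArTBS)oct-3-en-2-one; 9 tert-butyl(4-ethynylphenoxy)dimethylsilane; 10 4-[(tert-butyldimethylsilyl)oxy]benzaldehyde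
Product: 13 (4S,6S)-6-(TBSO)-8-(ArTBS)-4-[(E)-2-(ArTBS)ethenyl]-3-[hydroxy(ArTBS)methyl]octan-2-one (diastereomer mixture at C3 and the new carbinol carbon), via alkenylzirconocene chloride 11 (not isolated), via zirconium enolate 12 (not isolated)
Conditions: 9, Cp2Zr(H)Cl, THF, rt; then 8, [Rh(cod)(MeCN)2]BF4 (5 mol%), (S)-BINAP (6 mol%), rt; then 10, 0 °C; aq. NaHCO3
Reagents that add atoms: none
Why: Hydrozirconation gives the (E)-alkenylzirconocene, whose rhodium/BINAP-catalysed asymmetric 1,4-addition to the E enone sets C1′ (S) under ligand control, and the zirconium enolate thus formed only at C3 is trapped by aldehyde 10 in an aldol addition (three-component coupling); the two new aldol centres are removed in step 6.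

**Step 6**
Reactants: 13 aldol adduct
Product: 14 (3E,4S,6S)-6-(TBSO)-8-(ArTBS)-4-[(E)-2-(ArTBS)ethenyl]-3-[(ArTBS)methylidene]octan-2-one
Conditions: MsCl, Et3N (excess), CH2Cl2, 0 °C to rt
Reagents that add atoms: none
Why: Mesylation of the benzylic alcohol followed by E1cB elimination through the ketone enolate gives the conjugated enone, and the E isomer (aryl trans to acetyl) is the thermodynamic product from both diastereomers.

**Step 7**
Reactants: 14 α-arylidene methyl ketone
Product: 15 (3E,4S,6S)-6-(TBSO)-8-(ArTBS)-4-[(E)-2-(ArTBS)ethenyl]-3-[(ArTBS)methylidene]-2-(triethylsilyloxy)oct-1-ene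
Conditions: TESOTf, Et3N, Et2O, −78 to 0 °C
Reagents that add atoms: triethylsilyl trifluoromethanesulfonate, CC[Si](CC)(CC)OS(=O)(=O)C(F)(F)F
Why: Soft enolisation with silyl triflate and amine; the methyl group is the only enolisable position, so the 2-silyloxy-1,3-diene forms regiospecifically.

**Step 8**
Reactants: 15 2-silyloxy-1,3-diene; 3 3-(ArTBS)propanal
Product: 17 (2S,3R,6S)-2-(ArTBS)-6-[2-(ArTBS)ethyl]-3-[(1E,3S,5S)-5-(TBSO)-1,7-bis(ArTBS)hept-1-en-3-yl]oxan-4-one, via silyl enol ether cycloadduct 16 (not isolated)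
Conditions: [CrCl(L)] (5 mol%; L = doubly deprotonated Schiff base of 3-(1-adamantyl)-2-hydroxy-5-methylbenzaldehyde and (1R,2S)-1-aminoindan-2-ol), 4 Å MS, minimal EtOAc, rt; then TFA (cat.), wet CH2Cl2, 0 °C
Reagents that add atoms: none
Why: Aldehyde 3, bound to the chiral trivalent chromium Lewis acid, reacts with the s-cis conformer of diene 15 in an asynchronous [4+2] cycloaddition in which the silyl enol ether terminus C5 bonds to the carbonyl carbon C6 and the carbonyl oxygen O1 closes onto the benzylidene carbon C2; the closest known reaction type is the chromium Schiff-base-catalysed hetero-Diels–Alder reaction of 2-silyloxydienes with aliphatic aldehydes. The six-membered oxacycle is closed by intermolecular [4+2] cycloaddition (a stepwise Mukaiyama aldol followed by 6-endo-trig oxa-Michael closure would give the same two bonds). C6 (S) is set by the catalyst, which exposes the Re face of the bound aldehyde, and C2 is set cis to C6 by the endo transition state together with the E geometry of the benzylidene (aryl outside). C3 arises when the tetrasubstituted silyl enol ether 16 is hydrolysed: axial protonation, which is also the thermodynamic outcome, places the side chain equatorial and trans to the C2 aryl group. The step needs catalyst control over the resident C1′ centre, which is plausible because allylic 1,3-strain holds the C1′–H bond in the diene plane so that both diene faces are flanked alike, and it needs the carbonyl of 3 to be the only dienophile, which holds because the styrene and the diene itself are poor partners. Any 2,6-trans ketone should equilibrate to all-equatorial 17 by retro-oxa-Michael/oxa-Michael under the acidic hydrolysis.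

**Step 9**
Reactants: 17 tetrahydropyran-4-one
Product: 18 (2S,3S,4S,6S)-2-(ArTBS)-6-[2-(ArTBS)ethyl]-3-[(1E,3S,5S)-5-(TBSO)-1,7-bis(ArTBS)hept-1-en-3-yl]oxan-4-ol
Conditions: LiBH(s-Bu)3 (L-Selectride), THF, −78 °C; then aq. NH4Cl
Reagents that add atoms: none
Why: Substrate-controlled ketone reduction in which the bulky trialkylborohydride attacks the chair ketone from the equatorial side and gives the axial C4 alcohol (4S), cis to the C3 substituent.

**Step 10**
Reactants: 18 penta-TBS ether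
Product: 19 blepharocalyxin C, (2S,3S,4S,6S)-2-(4-hydroxyphenyl)-6-[2-(4-hydroxyphenyl)ethyl]-3-[(1E,3S,5S)-5-hydroxy-1,7-bis(4-hydroxyphenyl)hept-1-en-3-yl]oxan-4-ol
Conditions: Bu4NF, AcOH, THF, 0 °C to rt
Reagents that add atoms: none
Why: Fluoride-mediated cleavage of the four aryl and one alkyl silyl ethers, buffered with acetic acid so that no free phenoxide opens the benzylic C2–O1 bond.

**Compound list**

1 | tert-butyl(4-iodophenoxy)dimethylsilane | CC(C)(C)[Si](C)(C)Oc1ccc(I)cc1 | starting material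
2 | prop-2-en-1-ol | C=CCO | starting material
3 | 3-(ArTBS)propanal | CC(C)(C)[Si](C)(C)Oc1ccc(CCC=O)cc1 | intermediate
4 | allyltributylstannane | C=CC[Sn](CCCC)(CCCC)CCCC | starting material
5 | (S)-1-(ArTBS)hex-5-en-3-ol | C=CC[C@@H](O)CCc1ccc(O[Si](C)(C)C(C)(C)C)cc1 | intermediate
6 | (S)-3-(TBSO)-1-(ArTBS)hex-5-ene | C=CC[C@@H](O[Si](C)(C)C(C)(C)C)CCc1ccc(O[Si](C)(C)C(C)(C)C)cc1 | intermediate
7 | but-3-en-2-one | CC(=O)C=C | starting material
8 | (3E,6S)-6-(TBSO)-8-(ArTBS)oct-3-en-2-one | CC(=O)/C=C/C[C@@H](O[Si](C)(C)C(C)(C)C)CCc1ccc(O[Si](C)(C)C(C)(C)C)cc1 | intermediate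
9 | tert-butyl(4-ethynylphenoxy)dimethylsilane | C#Cc1ccc(O[Si](C)(C)C(C)(C)C)cc1 | starting material
10 | 4-[(tert-butyldimethylsilyl)oxy]benzaldehyde | O=Cc1ccc(O[Si](C)(C)C(C)(C)C)cc1 | starting material
11 | chlorobis(cyclopentadienyl)[(E)-2-(ArTBS)ethenyl]zirconium | Cl[Zr](/C=C/c1ccc(O[Si](C)(C)C(C)(C)C)cc1)(C1C=CC=C1)C1C=CC=C1 | intermediate
12 | chlorobis(cyclopentadienyl)zirconium (4S,6S)-6-(TBSO)-8-(ArTBS)-4-[(E)-2-(ArTBS)ethenyl]oct-2-en-2-olate | CC(C)(C)[Si](C)(C)Oc1ccc(/C=C/[C@H](C[C@@H](O[Si](C)(C)C(C)(C)C)CCc2ccc(O[Si](C)(C)C(C)(C)C)cc2)C=C(C)O[Zr](Cl)(C2C=CC=C2)C2C=CC=C2)cc1 | intermediate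
13 | (4S,6S)-6-(TBSO)-8-(ArTBS)-4-[(E)-2-(ArTBS)ethenyl]-3-[hydroxy(ArTBS)methyl]octan-2-one (diastereomer mixture at C3 and the carbinol carbon) | CC(C)(C)[Si](C)(C)Oc1ccc(/C=C/[C@H](C[C@@H](O[Si](C)(C)C(C)(C)C)CCc2ccc(O[Si](C)(C)C(C)(C)C)cc2)C(C(C)=O)C(O)c2ccc(O[Si](C)(C)C(C)(C)C)cc2)cc1 | intermediate
14 | (3E,4S,6S)-6-(TBSO)-8-(ArTBS)-4-[(E)-2-(ArTBS)ethenyl]-3-[(ArTBS)methylidene]octan-2-one | CC(C)(C)[Si](C)(C)Oc1ccc(/C=C/[C@H](C[C@@H](O[Si](C)(C)C(C)(C)C)CCc2ccc(O[Si](C)(C)C(C)(C)C)cc2)/C(C(C)=O)=C\c2ccc(O[Si](C)(C)C(C)(C)C)cc2)cc1 | intermediate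
15 | (3E,4S,6S)-6-(TBSO)-8-(ArTBS)-4-[(E)-2-(ArTBS)ethenyl]-3-[(ArTBS)methylidene]-2-(triethylsilyloxy)oct-1-ene | CC(C)(C)[Si](C)(C)Oc1ccc(/C=C/[C@H](C[C@@H](O[Si](C)(C)C(C)(C)C)CCc2ccc(O[Si](C)(C)C(C)(C)C)cc2)/C(C(=C)O[Si](CC)(CC)CC)=C\c2ccc(O[Si](C)(C)C(C)(C)C)cc2)cc1 | intermediate
16 | (2R,6S)-2-(ArTBS)-6-[2-(ArTBS)ethyl]-3-[(1E,3S,5S)-5-(TBSO)-1,7-bis(ArTBS)hept-1-en-3-yl]-4-(triethylsilyloxy)-5,6-dihydro-2H-pyran (2,6-cis) | CC(C)(C)[Si](C)(C)Oc1ccc(/C=C/[C@H](C[C@@H](O[Si](C)(C)C(C)(C)C)CCc2ccc(O[Si](C)(C)C(C)(C)C)cc2)C2=C(O[Si](CC)(CC)CC)C[C@H](CCc3ccc(O[Si](C)(C)C(C)(C)C)cc3)O[C@@H]2c4ccc(O[Si](C)(C)C(C)(C)C)cc4)cc1 | intermediate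
17 | (2S,3R,6S)-2-(ArTBS)-6-[2-(ArTBS)ethyl]-3-[(1E,3S,5S)-5-(TBSO)-1,7-bis(ArTBS)hept-1-en-3-yl]oxan-4-one (all substituents equatorial) | CC(C)(C)[Si](C)(C)Oc1ccc(/C=C/[C@H](C[C@@H](O[Si](C)(C)C(C)(C)C)CCc2ccc(O[Si](C)(C)C(C)(C)C)cc2)[C@@H]2[C@@H](c3ccc(O[Si](C)(C)C(C)(C)C)cc3)O[C@@H](CCc3ccc(O[Si](C)(C)C(C)(C)C)cc3)CC2=O)cc1 | intermediate
18 | (2S,3S,4S,6S)-2-(ArTBS)-6-[2-(ArTBS)ethyl]-3-[(1E,3S,5S)-5-(TBSO)-1,7-bis(ArTBS)hept-1-en-3-yl]oxan-4-ol (axial hydroxyl) | CC(C)(C)[Si](C)(C)Oc1ccc(/C=C/[C@H](C[C@@H](O[Si](C)(C)C(C)(C)C)CCc2ccc(O[Si](C)(C)C(C)(C)C)cc2)[C@@H]2[C@@H](c3ccc(O[Si](C)(C)C(C)(C)C)cc3)O[C@@H](CCc3ccc(O[Si](C)(C)C(C)(C)C)cc3)C[C@@H]2O)cc1 | intermediate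
19 | blepharocalyxin C, (2S,3S,4S,6S)-2-(4-hydroxyphenyl)-6-[2-(4-hydroxyphenyl)ethyl]-3-[(1E,3S,5S)-5-hydroxy-1,7-bis(4-hydroxyphenyl)hept-1-en-3-yl]oxan-4-ol | Oc1ccc(/C=C/[C@H](C[C@@H](O)CCc2ccc(O)cc2)[C@@H]2[C@@H](c3ccc(O)cc3)O[C@@H](CCc3ccc(O)cc3)C[C@@H]2O)cc1 | target

**Step count.** Total: 10 steps. Longest linear sequence: 10 steps (compound 1 to compound 19 through steps 1–10; aldehyde 3 is used again in step 8).

**Steps most likely to fail**

Step 8. The 3-branched diene may react too slowly at the weakly Lewis-acidic chromium centre, so that diene desilylation or an uncatalysed background reaction erodes conversion and facial control over the resident C1′ centre. The fallback sets out from enone 14 and returns at ketone 17. Enone 14 is converted with the matching antipode of diisopinocampheylboron chloride (Ipc2BCl) and Et3N into its boron enolate at the methyl group, which adds to the Re face of aldehyde 3 to give the δ-hydroxy enone F1. Treatment of the δ-hydroxy enone F1 with catalytic camphorsulfonic acid in CH2Cl2 closes the ring by 6-endo-trig oxa-Michael addition under thermodynamic control and gives 17.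

Step 5. Proton exchange between the zirconium enolate and the acidic methyl ketone or the aldol product may scramble the enolate regiochemistry or simply protonate it before it meets the electron-rich aldehyde. The fallback sets out from 8 and 9 and returns at 13. The same hydrozirconation and rhodium-catalysed 1,4-addition are run, but enolate 12 is silylated in the flask with Me3SiCl and isolated as the trimethylsilyl enol ether F2. A Mukaiyama aldol addition of the trimethylsilyl enol ether F2 to aldehyde 10 (BF3·OEt2, CH2Cl2, −78 °C) then forms the C2–C3 bond at the fixed enol carbon and gives 13.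

Step 10. Once the phenol para to C2 is free, basic fluoride may open the benzylic C2–O1 bond through a quinone methide and so erode the C2 configuration, while buffering strong enough to prevent this may leave the secondary silyl ether partly uncleaved. The fallback sets out from 18 and returns at 19 in two non-basic stages. HF·pyridine in THF/pyridine removes only the secondary alkyl silyl ether and gives the tetrakis(aryl silyl ether) diol F3. KHF2 in MeOH at rt then cleaves the four aryl silyl ethers of the diol F3 and gives 19.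

**Further compounds**

F1 | step 8 | (3S,6E,7S,9S)-9-(TBSO)-1,11-bis(ArTBS)-7-[(E)-2-(ArTBS)ethenyl]-3-hydroxy-6-[(ArTBS)methylidene]undecan-5-one | CC(C)(C)[Si](C)(C)Oc1ccc(/C=C/[C@H](C[C@@H](O[Si](C)(C)C(C)(C)C)CCc2ccc(O[Si](C)(C)C(C)(C)C)cc2)/C(C(=O)C[C@@H](O)CCc2ccc(O[Si](C)(C)C(C)(C)C)cc2)=C\c2ccc(O[Si](C)(C)C(C)(C)C)cc2)cc1
F2 | step 5 | (4S,6S)-6-(TBSO)-8-(ArTBS)-4-[(E)-2-(ArTBS)ethenyl]-2-(trimethylsilyloxy)oct-2-ene | CC(C)(C)[Si](C)(C)Oc1ccc(/C=C/[C@H](C[C@@H](O[Si](C)(C)C(C)(C)C)CCc2ccc(O[Si](C)(C)C(C)(C)C)cc2)C=C(C)O[Si](C)(C)C)cc1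
F3 | step 10 | (2S,3S,4S,6S)-2-(ArTBS)-6-[2-(ArTBS)ethyl]-3-[(1E,3S,5S)-5-hydroxy-1,7-bis(ArTBS)hept-1-en-3-yl]oxan-4-ol | CC(C)(C)[Si](C)(C)Oc1ccc(/C=C/[C@H](C[C@@H](O)CCc2ccc(O[Si](C)(C)C(C)(C)C)cc2)[C@@H]2[C@@H](c3ccc(O[Si](C)(C)C(C)(C)C)cc3)O[C@@H](CCc3ccc(O[Si](C)(C)C(C)(C)C)cc3)C[C@@H]2O)cc1
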